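**Retrosynthetic overview**
1. Target ⇒ C8=C9 enone with free O6–H: epoxide by hydroxyl-directed epoxidation, C10 carbinol by ketone reduction, angelate by esterification (no protecting groups).
2. Seven-membered ring (closed last) ⇒ C8–C9 bond: Lewis-acid addition of the enol-ether carbon C9 to the C8 ketal, then loss of ethylene glycol.
3. C4 carbinol ⇒ isopropyl Grignard addition to the cyclopentanone.
4. Key disconnection C1–C10 (C4=O and C10=O are 1,4-related): a 1-ethoxyvinyl metal (acetyl-anion equivalent) adds enantioselectively under copper catalysis to the β-carbon of a commercial methylcyclopentenone (the only ring bought in); the enolate is caught at C5 by the C6 aldehyde (C5–C6).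

Assumption: atoms carry daucane numbers (C1 ring-fusion carbon with methyl, C4 carbinol with isopropyl, C5 ring-fusion CH, C6 ester carbinol, C7 CH2, C8/C9 epoxide carbons, C10 secondary carbinol); α is the face of H5, β the face of the C1 methyl.

**Step 1**
Reactants: 1 ethyl 2-(2-methyl-1,3-dioxolan-2-yl)acetate (fructone)
Product: 2 2-(2-methyl-1,3-dioxolan-2-yl)acetaldehyde
Conditions: iBu2AlH (1.05 equiv), CH2Cl2, −78 °C; aq. potassium sodium tartrate
Reagents that add atoms: none
Why: Partial ester reduction: at −78 °C the aluminium hemiacetal survives until work-up and then gives the aldehyde; no stereocenter is formed.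

**Step 2**
Reactants: 2 2-(2-methyl-1,3-dioxolan-2-yl)acetaldehyde; 3 ethyl vinyl ether; 4 3-methylcyclopent-2-en-1-one
Product: 8 (2S,3S)-3-(1-ethoxyvinyl)-2-[(1S)-1-hydroxy-2-(2-methyl-1,3-dioxolan-2-yl)ethyl]-3-methylcyclopentan-1-one, via 1-ethoxyvinyllithium 5 (not isolated), via (1-ethoxyvinyl)diisobutylaluminium 6 (not isolated), via aluminium enolate 7 (not isolated)
Conditions: 3, t-BuLi, THF, −78 → 0 °C; iBu2AlCl, −78 °C; 4, Cu(OTf)2 (5 mol %), chiral sulfonate-bearing imidazolinium salt (NHC precursor, 6 mol %, enantiomer giving 3S), −30 → 0 °C; 2, −78 °C; aq. NaHCO3/potassium sodium tartrate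
Reagents that add atoms: none
Why: Proposed new method: the 1-ethoxyvinyl group (an acetyl-anion equivalent; C10 becomes a carbonyl carbon) is transmetalated from aluminium to the chiral NHC–copper centre and adds to the aluminium-activated β-carbon of 4, so the ligand fixes the quaternary centre C1 as S; the regiodefined aluminium enolate 7 then adds to 2 through a closed chair transition state on the face cis to methyl and trans to the bulkier ethoxyvinyl group, giving the trans-2,3 relationship (C5 S) and the anti ketol (C6 S); closest known reactions: NHC–Cu-catalysed asymmetric conjugate addition of silyl-substituted vinylaluminium reagents to 3-methylcyclopent-2-enone with aldol capture of the aluminium enolate, and racemic conjugate additions of α-alkoxyvinyl cuprates.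

**Step 3**
Reactants: 8 ketol from step 2; 9 isopropylmagnesium chloride
Product: 10 (1R,2S,3S)-3-(1-ethoxyvinyl)-2-[(1S)-1-hydroxy-2-(2-methyl-1,3-dioxolan-2-yl)ethyl]-3-methyl-1-(propan-2-yl)cyclopentan-1-ol
Conditions: iPrMgCl (2.5 equiv), LaCl3·2LiCl (30 mol %), THF, −20 °C; pH 7 phosphate buffer
Reagents that add atoms: none
Why: Lanthanum-salt-promoted Grignard 1,2-addition (enolisation and reduction suppressed): the nucleophile enters the cyclopentanone face opposite the adjacent C5 side chain, held on the β face as a chelated alkoxide, so the new hydroxyl is cis to that chain (C4 R); enol ether and ketal are inert.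

**Step 4**
Reactants: 10 diol from step 3
Product: 13 (1S,4R,5S,6S)-4,6-dihydroxydauc-8-en-10-one [(3R,3aS,4S,8aS)-3,4-dihydroxy-6,8a-dimethyl-3-(propan-2-yl)-2,3,3a,4,5,8a-hexahydroazulen-8(1H)-one; trans-fused], via bridged mixed ketal 11 (not isolated), via hydroxyethoxy ketone 12 (not isolated)
Conditions: BF3·OEt2 (10 mol %), CH2Cl2 (0.01 M), −40 → 0 °C; then 1 M HCl, THF, 23 → 40 °C
Reagents that add atoms: water, O
Why: Intramolecular Lewis-acid condensation of an enol ether with a ketal (Mukaiyama/Müller-Cunradi–Pieroh type): the enol ether can only attack through C9 and the ketal can only ionise at C8, so the seven-membered ring closes between the two trans-disposed arms; aqueous acid then hydrolyses the mixed ketal and eliminates ethylene glycol to the conjugated enone, leaving no new stereocenter.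

**Step 5**
Reactants: 13 enone diol from step 4; 14 angelic acid [(Z)-2-methylbut-2-enoic acid]
Product: 16 (1S,4R,5S,6S)-6-angeloyloxy-4-hydroxydauc-8-en-10-one, via angelic mixed anhydride 15 (not isolated)
Conditions: 14, 2,4,6-Cl3C6H2COCl, Et3N, toluene, 23 °C; then 13, 60 °C (no DMAP)
Reagents that add atoms: none
Why: Yamaguchi mixed-anhydride esterification: only the secondary C6 hydroxyl reacts (the C4 hydroxyl is tertiary), and leaving out nucleophilic catalysts keeps the Z (angelate) geometry.

**Step 6**
Reactants: 16 angelate enone from step 5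
Product: 17 (1S,4R,5S,6S,10R)-6-angeloyloxydauc-8-ene-4,10-diol (4β-OH, 10α-OH)
Conditions: (S)-Me-CBS oxazaborolidine (20 mol %), catecholborane (1.5 equiv), toluene, −78 °C
Reagents that add atoms: none
Why: Corey–Bakshi–Shibata reduction: catalyst-controlled 1,2-hydride delivery to the β face of the enone carbonyl, with the fully substituted C1 as the large group, gives the 10α (10R) allylic alcohol; ester and alkenes are untouched.

**Step 7**
Reactants: 17 allylic alcohol from step 6
Product: 18 (1S,4R,5S,6S,8R,9S,10S)-6-angeloyloxy-8,9-epoxydaucane-4,10-diol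
Conditions: VO(acac)2 (5 mol %), t-BuOOH (1.5 equiv), CH2Cl2, 0 → 23 °C
Reagents that add atoms: tert-butyl hydroperoxide, CC(C)(C)OO
Why: Vanadium-catalysed hydroxyl-directed epoxidation: the allylic 10α-hydroxyl binds the metal peroxide and delivers oxygen to the same (α) face of C8=C9, giving the cis epoxy alcohol (8R,9S); the electron-poor angelate alkene does not react.

**Compound list**
1 | ethyl 2-(2-methyl-1,3-dioxolan-2-yl)acetate (fructone) | CCOC(=O)CC1(C)OCCO1 | starting material
2 | 2-(2-methyl-1,3-dioxolan-2-yl)acetaldehyde | O=CCC1(C)OCCO1 | intermediate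
3 | ethyl vinyl ether | C=COCC | starting material
4 | 3-methylcyclopent-2-en-1-one | CC1=CC(=O)CC1 | starting material
5 | 1-ethoxyvinyllithium | [Li]C(=C)OCC | intermediate
6 | (1-ethoxyvinyl)diisobutylaluminium | C=C(OCC)[Al](CC(C)C)CC(C)C | intermediate
7 | diisobutylaluminium enolate of (3S)-3-(1-ethoxyvinyl)-3-methylcyclopentanone (C=C toward the carbon next to the quaternary centre) | C=C(OCC)[C@@]1(C)CCC(O[Al](CC(C)C)CC(C)C)=C1 | intermediate
8 | (2S,3S)-3-(1-ethoxyvinyl)-2-[(1S)-1-hydroxy-2-(2-methyl-1,3-dioxolan-2-yl)ethyl]-3-methylcyclopentan-1-one | C=C(OCC)[C@@]1(C)CCC(=O)[C@@H]1[C@@H](O)CC2(C)OCCO2 | intermediate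
9 | isopropylmagnesium chloride | CC(C)[Mg]Cl | starting material
10 | (1R,2S,3S)-3-(1-ethoxyvinyl)-2-[(1S)-1-hydroxy-2-(2-methyl-1,3-dioxolan-2-yl)ethyl]-3-methyl-1-(propan-2-yl)cyclopentan-1-ol | C=C(OCC)[C@@]1(C)CC[C@@](O)(C(C)C)[C@@H]1[C@@H](O)CC2(C)OCCO2 | intermediate
11 | ring-closed mixed ketal: C10 carries OEt and one end of an O–CH2CH2–O bridge to C8 (bridge face not assigned) | O[C@H]1CC2(C)CC(OCC)(OCCO2)[C@@]3(C)CC[C@@](O)(C(C)C)[C@H]13 | intermediate
12 | (1S,4R,5S,6S)-4,6-dihydroxy-8-(2-hydroxyethoxy)daucan-10-one (C8 epimers) | O[C@H]1CC(C)(OCCO)CC(=O)[C@@]2(C)CC[C@@](O)(C(C)C)[C@H]12 | intermediate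
13 | (1S,4R,5S,6S)-4,6-dihydroxydauc-8-en-10-one | O[C@H]1CC(C)=CC(=O)[C@@]2(C)CC[C@@](O)(C(C)C)[C@H]12 | intermediate
14 | angelic acid, (Z)-2-methylbut-2-enoic acid | C/C=C(/C)C(=O)O | starting material
15 | (Z)-2-methylbut-2-enoic 2,4,6-trichlorobenzoic anhydride | C/C=C(/C)C(=O)OC(=O)c1c(Cl)cc(Cl)cc1Cl | intermediate
16 | (1S,4R,5S,6S)-6-angeloyloxy-4-hydroxydauc-8-en-10-one | C/C=C(/C)C(=O)O[C@H]1CC(C)=CC(=O)[C@@]2(C)CC[C@@](O)(C(C)C)[C@H]12 | intermediate
17 | (1S,4R,5S,6S,10R)-6-angeloyloxydauc-8-ene-4,10-diol | C/C=C(/C)C(=O)O[C@H]1CC(C)=C[C@@H](O)[C@@]2(C)CC[C@@](O)(C(C)C)[C@H]12 | intermediate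
18 | (1S,4R,5S,6S,8R,9S,10S)-6-angeloyloxy-8,9-epoxydaucane-4,10-diol | C/C=C(/C)C(=O)O[C@H]1C[C@@]2(C)O[C@H]2[C@@H](O)[C@@]2(C)CC[C@@](O)(C(C)C)[C@H]12 | target

**Totals**
Total step count: 7. Longest linear sequence: 7 steps (1 → 2 → 8 → 10 → 13 → 16 → 17 → 18).

**Three steps most likely to fail**

Step 2. Transfer of an α-alkoxyvinyl group through the chiral copper catalyst is untested, and so are the ee on this five-membered enone and the aldol capture. Fallback, setting out from 4 and 2 and coming back at 13: use the silicon-masked acetyl-anion equivalent that is established for this enone class. Hydroalumination of ethynyltrimethylsilane with iBu2AlH gives [1-(trimethylsilyl)ethenyl]diisobutylaluminium F1, which is added to 4 with the same copper/NHC catalyst. Aldol capture with 2 gives silylvinyl ketol F2, and iPrMgCl/LaCl3·2LiCl gives silylvinyl diol F3. mCPBA then converts the vinylsilane into epoxysilane F4 (no other alkene is present). Aqueous formic acid opens the epoxysilane to the methyl ketone and removes the ketal, giving diketone F5. p-TsOH closes F5 to 13 by aldol condensation: the hindered C10 ketone can only enolise toward C9, the unhindered C8 ketone is the electrophile, and closure from C7 onto C10 would need a trans-fused bicyclo[3.3.0]octene.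

Step 4. The seven-membered closure may lose to ketal exchange with the free hydroxyls or to proton-catalysed scrambling of the two masked ketones. Fallback, setting out from 4 and coming back at 13: make the C8=C9 bond by ring-closing metathesis instead. Dess–Martin oxidation of commercial 3-methylbut-3-en-1-ol gives 3-methylbut-3-enal F6, used fresh in place of 2 in the step-2 protocol to give methallyl ketol F7. The step-3 conditions give methallyl diol F8. Eschenmoser's salt (CH2=NMe2+ I−) reacts at the enol-ether carbon and, after aqueous work-up, gives Mannich base F9. Heating its hydroiodide expels dimethylamine to give vinyl ketone F10. Second-generation Hoveyda–Grubbs catalyst (toluene, 80 °C) closes F10 to 13 with loss of ethene.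

Step 6. The ring ketone has its own facial bias (axial C1 methyl on the β face, concave ring underside on the α face) that may oppose the catalyst, and the wrong C10 epimer would also send the epoxide to the wrong face. Fallback, setting out from 16 and coming back at 17: give up borane delivery and reduce enzymatically, screening NADPH-dependent ketoreductases of both facial preferences (isopropanol as terminal reductant, pH 7 buffer/DMSO); no new compound is made (F0).

**Further compounds**
F1 | step 2 | [1-(trimethylsilyl)ethenyl]diisobutylaluminium | C=C([Si](C)(C)C)[Al](CC(C)C)CC(C)C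
F2 | step 2 | (2S,3S)-2-[(1S)-1-hydroxy-2-(2-methyl-1,3-dioxolan-2-yl)ethyl]-3-methyl-3-[1-(trimethylsilyl)ethenyl]cyclopentan-1-one | C=C([Si](C)(C)C)[C@@]1(C)CCC(=O)[C@@H]1[C@@H](O)CC2(C)OCCO2
F3 | step 2 | (1R,2S,3S)-2-[(1S)-1-hydroxy-2-(2-methyl-1,3-dioxolan-2-yl)ethyl]-3-methyl-1-(propan-2-yl)-3-[1-(trimethylsilyl)ethenyl]cyclopentan-1-ol | C=C([Si](C)(C)C)[C@@]1(C)CC[C@@](O)(C(C)C)[C@@H]1[C@@H](O)CC2(C)OCCO2
F4 | step 2 | epoxysilane of F3, 2-(trimethylsilyl)oxiran-2-yl in place of the silylvinyl group (epoxide carbon epimers) | C[Si](C)(C)C1(CO1)[C@@]2(C)CC[C@@](O)(C(C)C)[C@@H]2[C@@H](O)CC3(C)OCCO3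
F5 | step 2 | diketone, 10 with C10 as acetyl and C8 as methyl ketone (configuration as in 10) | CC(=O)[C@@]1(C)CC[C@@](O)(C(C)C)[C@@H]1[C@@H](O)CC(C)=O
F6 | step 4 | 3-methylbut-3-enal | C=C(C)CC=O
F7 | step 4 | ketol as 8 with 2-methylprop-2-enyl in place of the dioxolanylmethyl group | C=C(OCC)[C@@]1(C)CCC(=O)[C@@H]1[C@@H](O)CC(C)=C
F8 | step 4 | diol as 10 with 2-methylprop-2-enyl in place of the dioxolanylmethyl group | C=C(OCC)[C@@]1(C)CC[C@@](O)(C(C)C)[C@@H]1[C@@H](O)CC(C)=C
F9 | step 4 | Mannich base, 3-(dimethylamino)propanoyl in place of the ethoxyvinyl group of F8 | CN(C)CCC(=O)[C@@]1(C)CC[C@@](O)(C(C)C)[C@@H]1[C@@H](O)CC(C)=C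
F10 | step 4 | vinyl ketone, prop-2-enoyl in place of the ethoxyvinyl group of F8 | C=CC(=O)[C@@]1(C)CC[C@@](O)(C(C)C)[C@@H]1[C@@H](O)CC(C)=C
F0 | step 6 | none | none
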